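Between 60.0 h and 192 h the blue flask's target readings span 1 percentage point without a trend, against a scatter of 0.5 points.

| flask | starting material | temperature | remark | time |
|---|---|---|---|---|
| blue | 0.050 M | 25 °C | the very flask that is asked about, followed so far |  |
| teal | 0.034 M | 25 °C | run made earlier |  |
| flask | 0.050 M | 25 °C |  | 8.0 d |

| run | time / h | target / % |
|---|---|---|
| blue | 15.0 | 26.6 |
| blue | 25.0 | 24.4 |
| blue | 40.0 | 22.8 |
| blue | 60.0 | 21.8 |
| blue | 72.0 | 20.9 |
| blue | 120 | 21.9 |
| blue | 192 | 21.3 |
| teal | 1.00 | 28.5 |
| teal | 1.33 | 32.6 |
| teal | 2.00 | 36.1 |
| teal | 3.00 | 37.7 |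
| teal | 5.00 | 37.1 |
| teal | 8.00 | 32.4 |
| teal | 12.0 | 29.0 |

(scatter of a reading: 0.5 percentage points)

- eta: at 8.0 d raise the temperature by 20 K, then wait 2.5 d
- epsilon: at 8.0 d add starting material, 50.0 % of the amount charged, then wait 2.5 d
- alpha: at 8.0 d take out 90 % of the target then present, then wait 2.5 d
- zeta: change nothing and wait 2.5 d more

- removed target is counted in
- the earlier runs do not show what temperature does; that part of a forecast is a guess
- additions bring no volume worth counting

1. target, in percent of the starting material first charged, at 8.0 d
2. which option adds most target ("none" when 2 percentage points or less is all one gets) (eta / epsilon / alpha / zeta / none)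
3. target present, with what was taken out counted in, in percent of the starting material first charged, after epsilon
4. target present, with what was taken out counted in, in percent of the starting material first charged, after alpha

The time of looking matters little, because the blue readings are flat on both sides of 72.0 h and 8.0 d falls at the last one. The charge seems to matter little too. The teal flask, with c(starting material) = 0.034 M, reads 29.0 % at 12.0 h, and the blue flask, with c(starting material) = 0.050 M, reads 26.6 % at 15.0 h; I read these as one falling curve. Temperature may matter most, but both runs stand at 25 °C, so eta has no reckoning. The plateau matters directly, since epsilon brings the material to 150 % of the charge and an error in the plateau passes into epsilon's figure in that proportion.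

The equilibrium share, the fraction of the material in the flask standing as target under thermodynamic control, is the mean of the flat blue readings: 21.5 %. The blue excess over it gives a read half-life of 12.8 h, and because this is shorter than the further 2.5 d, I take each disturbed flask to regain the share. My reckoning gives 21.5 % now and 32.2 % after epsilon, a gain of 11 points. After alpha it gives 36.7 %, a larger gain of 15 points.

The forecast gives 21.4 %, 32.2 % and 36 %, the last slightly below my figure, and chooses alpha, noting that “heating is a guess”.

The flask gives 21.6 % at 8.0 d, 32.6 % after epsilon and 36.8 % after alpha, but the best option is eta, adding 24 points against 15 points for alpha.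

    starting material ⇌ target (K = 2.50, k = 0.635 h⁻¹, Ea = 101 kJ mol⁻¹, ΔH = 25.0 kJ mol⁻¹)
    starting material ⇌ isomer of the product A (K = 5.52, k = 0.199 h⁻¹, Ea = 105 kJ mol⁻¹, ΔH = −25.0 kJ mol⁻¹)
    starting material ⇌ third isomer (K = 0.780, k = 0.808 h⁻¹, Ea = 103 kJ mol⁻¹, ΔH = −4.00 kJ mol⁻¹)
    target ⇌ isomer of the product B (K = 0.700, k = 0.0754 h⁻¹, Ea = 99.0 kJ mol⁻¹, ΔH = −51.0 kJ mol⁻¹)
    (constants at 25 °C)

The neighbour flask at 50 °C holds 52.2 % target at 8.0 d, and the one at 10 °C holds 12.5 %. Divided by the material after epsilon, 150 % of the charge, 32.6 % returns a share of 21.8 %, beside the 21.5 % read from the blue run. Carried to the teal flask, the share predicts 21.5 %, and that flask left to 8.0 d stands at 21.6 %.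

(The data come from a simulation for substances that don't exist; scatter was added.)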